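## The problem

- The target is a (2S)-flavanone. Ring A carries a methoxy group at C5, a free hydroxyl at C7 and, at C8, a (2R)-5-hydroxy-5-methyl-2-(prop-1-en-2-yl)hexyl chain. Ring B is a 4-hydroxy-2-methoxyphenyl group.
- The two stereocentres, C2 of ring C and C2'' of the chain, are separated by an aromatic ring and five bonds. Neither can bias the other, so C2'' must come from an auxiliary and C2 from a catalyst, and the fragments must be joined without disturbing C2''.
- C2 is the fragile centre. With the C4 carbonyl in place, base opens ring C to the 2'-hydroxychalcone, and the electron-rich ring B makes the C2–O1 bond ionisable in strong acid.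
- The chain adds two cation precursors, a 1,1-disubstituted alkene and a tertiary alcohol. They exclude hydrogenolysis and strong acid, and the alkene can cyclise onto the C7 hydroxyl.
- Ring A is pentasubstituted, and the two oxygens flanking the chain must be told apart (one becomes O1, the other the C7 hydroxyl). The 2-alkyl-5-methoxyresorcinol core is symmetric, so this reduces to one desymmetrising event.
- The enabling feature is that O1–C8a=C4a–C4 of ring C is a masked 1-oxadiene, an ortho-quinone methide of ring A with C4 as methide carbon, while C2–C3 with ring B is an electron-rich styrene. If C4 is carried as a methoxy-bearing carbon at the alcohol oxidation level, ring C and C2 can be formed in one (4+2) event with no enolisable carbonyl present.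

## Retrosynthesis

**Protecting groups (30 from 29).** Only the O–C and O–Si bonds to protecting groups are cut. Target 30 is traced to flavanone 29, with both phenols as methoxymethyl ethers and the tertiary alcohol as a triethylsilyl ether. Acid-labile groups are preferred because base opens the flavanone and hydrogen would saturate the isopropenyl group. Precursor 29 is no simpler in skeleton but is free of acidic protons. The forward step must stay below the acidity at which the tertiary carbinol or the alkene ionise.

**Oxidation level at C4 (29 from 28 from 27).** No skeletal bond is cut; the C4 carbonyl is replaced by a hydroxyl (28) and then a methoxy group (27). Against keeping the ketone throughout, this removes the retro-oxa-Michael pathway at the moment C2 is created. The price is two functional-group steps. They require the C4–O bond, activated by three oxygen donors on ring A, to ionise more readily than the acetals, and a neutral oxidant.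

**Ring C (27 from 20, 23 and 24).** The O1–C2 and C3–C4 bonds are cut, leading to salicylaldehyde 20, styrene 23 and trimethyl orthoformate 24, through acetal 25 and methide 26. Cutting O1–C2 alone gives a chalcone whose closure is reversible and hard to render enantioselective. Cutting C2–C1' requires a hindered aryl nucleophile to add to a deactivated chromone. The double cut removes ring C and both of its stereocentres and leaves a benzaldehyde and a two-step styrene. The forward reaction must select one face at C2 under a chiral acid, join the styrene CH2 to C4, and prefer the styrene over the isopropenyl group.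

**Formyl group and desymmetrisation (20 from 19 from 17).** The C4a–C4 bond is cut and the acetal on the future O1 is restored, giving aldehyde 19 and then the symmetric arene 17 (through aryllithium 18). Phenol ortho-formylation after statistical mono-protection would waste half the material. Here the two ring positions of 17 are equivalent, and the acetal next to the new formyl group is distinguished by chelation. The precursor loses one substituent and gains a mirror plane. The forward steps require ring lithiation rather than benzylic lithiation, and cleavage of one of two acetals.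

**Chain to ring (17 from 15 and 11).** The C8–C1'' bond is cut to aryl iodide 15 and alkyl iodide 11, joined through zinc reagent 16. Direct substitution by aryllithium 14 risks elimination, since the β-hydrogen of 11 is allylic and tertiary. Benzylation of a chiral enolate would need a trioxygenated benzyl halide too labile to handle. Iodide 15 goes back through 14 and bis-acetal 13 to 5-methoxyresorcinol 12. The coupling must join two hindered partners without β-hydride elimination.

**Chain (11 from 10, 9, 8, 7, then 4 and 5; 4 from 1 and 2).** The C2''–C3'' bond is cut by deconjugative alkylation of imide 4 with prenyl bromide 5 through dienolate 6. The isopropenyl group is not made by olefination but emerges from the senecioyl unit, and the auxiliary from 1 sets C2''. The tertiary alcohol is drawn from the prenyl alkene of 7 by epoxidation (8) and hydride opening (9). Iodide 10 and its silyl ether 11 follow. Alkylation with an unactivated oxygenated iodide would be shorter on paper but is poorly suited to imide enolates. All precursors are commodity chemicals. The forward sequence requires the peracid to distinguish a trisubstituted from a 1,1-disubstituted alkene.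

**Styrene (23 from 22 from 21).** The vinyl C=C bond is cut to aldehyde 22, and the acetal O–C bond to 4-hydroxy-2-methoxybenzaldehyde 21. No alternative is shorter. The forward steps are a phenol protection and a methylenation.

## Roads not taken

**Alternative 1:** Aryne insertion into a cinnamic acid.
- **Cut:** both bonds from ring A to the C3 bridge, C8a–O and C4a–C4.
- **Forward step:** fluoride strips silicon and triflate from the silylaryl triflate A2. The carboxylate of cinnamic acid A3 adds across the transient C4a–C8a triple bond, and the acyl group migrates to C4a to give 2'-hydroxychalcone A1.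
- **Merits:** all flavanone carbons are assembled in one near-neutral step. The C5 methoxy group directs the oxygen nucleophile to the distal carbon C8a, as required.
- **Weak points:** A2 is a hexasubstituted benzene needing its own long synthesis. The attacked carbon is flanked by the branched chain. Simple O-arylation without acyl shift competes. No ring is closed and no stereocentre is set. A1 must still be closed to 29, an equilibrium that is difficult to control enantioselectively for an unactivated chalcone.
- **Comparison:** the reaction type is precedented on simple arynes, so this step is arguably on firmer ground than step 14. Against that, the chosen plan makes ring C and C2 together, and its ring A precursor 20 is five steps from a purchased phenol.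

**Alternative 2:** Benzannulation of ring A around the chain.
- **Cut:** the C8–C8a and C6–C7 bonds of ring A.
- **Forward step:** heating 3-methoxycyclobutenone A5 opens the four-membered ring. The resulting ketene function combines with siloxyalkyne A6, and a cascade of electrocyclic steps gives resorcinol mono-silyl ether A4.
- **Merits:** the ring A substitution pattern is unambiguous. The two oxygens flanking the chain emerge already differentiated, one free and one silylated. This is better than the chosen plan, which needs lithiation and a chelation-controlled deprotection (steps 10 and 11) for the same result.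
- **Weak points:** it does nothing for ring C or C2. After A4, formylation to the silyl analogue A7 of aldehyde 20 and a ring C construction are still required, so it replaces steps 7 to 11 and not the key step. A6 requires homologation of the chain acid to a sensitive ynol ether, and A5 must be prepared. A benzene ring that can be bought as 12 is built from scratch.
- **Comparison:** the chosen plan uses the symmetry of 12 and two directed lithiations to reach 20 in fewer operations.

**Alternative 3:** Ring A folded onto a preformed dihydropyranone.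
- **Cut:** the C4a–C5 bond.
- **Forward step:** heating dioxinone A9 unmasks a ketene carbon (the future C5). The nucleophilic C4a of the dihydropyranone attacks it, and ring A aromatises to 5,7-dihydroxyflavanone A8.
- **Merits:** C2 is set early on the pyranone by an established catalytic asymmetric hetero-Diels–Alder reaction of aldehyde 22. On absolute configuration this road is more secure than the chosen one. No aromatic substitution chemistry is needed.
- **Weak points:** A8 has both the C5 and C7 hydroxyls free. The target needs the methyl group on the chelated, less reactive C5 oxygen, which costs protection, basic methylation (with risk of ring opening at C2) and deprotection. A9 carries an acidic methine at the future C8 and must be assembled linearly with the chiral chain introduced early. Thermolysis above 100 °C exposes the 2-aryl-dihydropyranone to retro-Michael racemisation.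
- **Comparison:** the chosen plan has the C5 methoxy group in place from the start and joins the chain late. It accepts a less certain step for setting C2.

Key step: step 14

Assumption: the sense of induction of the chiral phosphoric acid in step 14 cannot be predicted with confidence. The acid is to be used as the enantiomer that screening shows to favour the (2S) series. The remote chain centre should not bias either face.

## Route

Step 1
Reactants: 1 (S)-4-benzyloxazolidin-2-one; 2 3-methylbut-2-enoyl chloride
Product: 4 (S)-4-benzyl-3-(3-methylbut-2-enoyl)oxazolidin-2-one, via N-lithio oxazolidinone 3 (not isolated)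
Conditions: n-BuLi, THF, −78 °C; then 2, −78 → 0 °C
Reagents that add atoms: none
Why: N-acylation of a lithiated oxazolidinone with an acid chloride, the standard preparation of N-enoyl imides; no stereocentre is touched.

Step 2
Reactants: 4 (S)-4-benzyl-3-(3-methylbut-2-enoyl)oxazolidin-2-one; 5 1-bromo-3-methylbut-2-ene
Product: 7 (4S)-4-benzyl-3-[(2S)-5-methyl-2-(prop-1-en-2-yl)hex-4-enoyl]oxazolidin-2-one, via sodium dienolate 6 (not isolated)
Conditions: NaN(SiMe3)2, THF, −78 °C; then 5, −78 → −40 °C
Reagents that add atoms: none
Why: Deconjugative Evans alkylation: γ-deprotonation gives the chelated (Z)-dienolate 6, which reacts at its α-carbon with the allylic bromide on the face opposite the benzyl group. This sets C2'' as (2S) at this stage and unveils the isopropenyl group.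

Step 3
Reactants: 7 (4S)-4-benzyl-3-[(2S)-5-methyl-2-(prop-1-en-2-yl)hex-4-enoyl]oxazolidin-2-one
Product: 8 (4S)-4-benzyl-3-{(2S)-2-[(3,3-dimethyloxiran-2-yl)methyl]-3-methylbut-3-enoyl}oxazolidin-2-one (both epimers at the oxirane carbon)
Conditions: mCPBA (1.05 equiv), NaHCO3, CH2Cl2, −10 → 0 °C
Reagents that add atoms: 3-chloroperbenzoic acid, O=C(OO)c1cccc(Cl)c1
Why: Prilezhaev epoxidation; the trisubstituted prenyl alkene is the more nucleophilic one, and the 1,1-disubstituted alkene is further deactivated by the adjacent acyl group and shielded by the auxiliary. The new oxirane centre need not be controlled, since step 4 erases it.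

Step 4
Reactants: 8 (4S)-4-benzyl-3-{(2S)-2-[(3,3-dimethyloxiran-2-yl)methyl]-3-methylbut-3-enoyl}oxazolidin-2-one
Product: 9 (2S)-5-methyl-2-(prop-1-en-2-yl)hexane-1,5-diol
Conditions: LiAlH4, THF, 0 °C → reflux; H2O, aq. NaOH
Reagents that add atoms: none
Why: Hydride reduction cleaves the imide to the primary alcohol with release of the auxiliary and opens the trisubstituted epoxide at its less substituted carbon to give the tertiary alcohol. C2'' is not enolisable once the acyl group is reduced and is retained.

Step 5
Reactants: 9 (2S)-5-methyl-2-(prop-1-en-2-yl)hexane-1,5-diol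
Product: 10 (5S)-6-iodo-2-methyl-5-(prop-1-en-2-yl)hexan-2-ol
Conditions: I2, PPh3, imidazole, CH2Cl2, 0 °C → rt
Reagents that add atoms: iodine, II
Why: Appel-type iodination is selective for the primary hydroxyl because the tertiary alcohol is too hindered to form the alkoxyphosphonium salt.

Step 6
Reactants: 10 (5S)-6-iodo-2-methyl-5-(prop-1-en-2-yl)hexan-2-ol
Product: 11 triethyl{[(5S)-6-iodo-2-methyl-5-(prop-1-en-2-yl)hexan-2-yl]oxy}silane
Conditions: Et3SiOTf, 2,6-lutidine, CH2Cl2, −40 → 0 °C
Reagents that add atoms: triethylsilyl trifluoromethanesulfonate, CC[Si](CC)(CC)OS(=O)(=O)C(F)(F)F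
Why: Silylation of a tertiary alcohol with a silyl triflate and a hindered base. The silyl ether removes the acidic proton for the organometallic steps and later keeps the carbinol out of orthoester exchange.

Step 7
Reactants: 12 5-methoxyresorcinol
Product: 13 1-methoxy-3,5-bis(methoxymethoxy)benzene
Conditions: NaH, CH3OCH2Cl, DMF, 0 °C → rt
Reagents that add atoms: chloromethyl methyl ether, COCCl
Why: Williamson-type O-alkylation of both phenoxides; the acetals serve as directing groups in steps 8 and 10.

Step 8
Reactants: 13 1-methoxy-3,5-bis(methoxymethoxy)benzene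
Product: 15 2-iodo-5-methoxy-1,3-bis(methoxymethoxy)benzene, via aryllithium 14 (not isolated)
Conditions: n-BuLi, THF, 0 °C; then I2, −78 °C → rt
Reagents that add atoms: iodine, II
Why: Directed ortho-metalation at the position flanked by two chelating acetals, which are stronger directors than the methoxy group, followed by iodine quench. Any isomer from lithiation next to the methoxy group can be removed at this stage.

Step 9
Reactants: 11 triethyl{[(5S)-6-iodo-2-methyl-5-(prop-1-en-2-yl)hexan-2-yl]oxy}silane; 15 2-iodo-5-methoxy-1,3-bis(methoxymethoxy)benzene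
Product: 17 triethyl{[(5R)-6-[4-methoxy-2,6-bis(methoxymethoxy)phenyl]-2-methyl-5-(prop-1-en-2-yl)hexan-2-yl]oxy}silane, via alkylzinc iodide 16 (not isolated)
Conditions: 11, Zn dust (activated with BrCH2CH2Br, Me3SiCl), LiCl, THF, 40 °C; then 15, Pd(OAc)2 (5 mol %), 2-dicyclohexylphosphino-2',6'-dimethoxybiphenyl (10 mol %), THF, 50 °C
Reagents that add atoms: none
Why: Negishi coupling: zinc inserts into the primary C–I bond, and 16 transmetalates to the arylpalladium iodide formed from 15 and zerovalent palladium. The bulky biaryl phosphine favours reductive elimination over β-hydride elimination. C2'' is not involved; its descriptor becomes R only because the priorities change.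

Step 10
Reactants: 17 triethyl{[(5R)-6-[4-methoxy-2,6-bis(methoxymethoxy)phenyl]-2-methyl-5-(prop-1-en-2-yl)hexan-2-yl]oxy}silane
Product: 19 6-methoxy-2,4-bis(methoxymethoxy)-3-[(2R)-5-methyl-2-(prop-1-en-2-yl)-5-(triethylsilyloxy)hexyl]benzaldehyde, via aryllithium 18 (not isolated)
Conditions: n-BuLi, TMEDA, THF, −20 → 0 °C; then DMF, −78 °C → rt
Reagents that add atoms: N,N-dimethylformamide, CN(C)C=O
Why: Directed ortho-metalation at either of the two equivalent ring positions, each flanked by an acetal and the methoxy group, then formylation. The symmetry of 17 removes any regiochemical question.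

Step 11
Reactants: 19 6-methoxy-2,4-bis(methoxymethoxy)-3-[(2R)-5-methyl-2-(prop-1-en-2-yl)-5-(triethylsilyloxy)hexyl]benzaldehyde
Product: 20 2-hydroxy-6-methoxy-4-(methoxymethoxy)-3-[(2R)-5-methyl-2-(prop-1-en-2-yl)-5-(triethylsilyloxy)hexyl]benzaldehyde
Conditions: MgBr2·OEt2 (2.5 equiv), Et2O/CH2Cl2, 0 °C → rt
Reagents that add atoms: none
Why: Chelation-controlled acetal cleavage: magnesium bridges the formyl oxygen and the neighbouring acetal oxygen, so only the methoxymethyl group ortho to the aldehyde is lost. The para acetal, the methyl ether and the silyl ether lack this activation.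

Step 12
Reactants: 21 4-hydroxy-2-methoxybenzaldehyde
Product: 22 2-methoxy-4-(methoxymethoxy)benzaldehyde
Conditions: CH3OCH2Cl, i-Pr2NEt, CH2Cl2, 0 °C → rt
Reagents that add atoms: chloromethyl methyl ether, COCCl
Why: O-alkylation of an acidic para-formyl phenol with an amine base; a routine protection.

Step 13
Reactants: 22 2-methoxy-4-(methoxymethoxy)benzaldehyde
Product: 23 2-methoxy-4-(methoxymethoxy)-1-vinylbenzene
Conditions: Ph3PCH3Br, KOtBu, THF, 0 °C → rt
Reagents that add atoms: methyltriphenylphosphonium bromide, C[P+](c1ccccc1)(c1ccccc1)c1ccccc1.[Br-]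
Why: Wittig methylenation of an aromatic aldehyde; the styrene is used soon after preparation because it polymerises readily.

Step 14
Reactants: 20 2-hydroxy-6-methoxy-4-(methoxymethoxy)-3-[(2R)-5-methyl-2-(prop-1-en-2-yl)-5-(triethylsilyloxy)hexyl]benzaldehyde; 23 2-methoxy-4-(methoxymethoxy)-1-vinylbenzene; 24 trimethyl orthoformate
Product: 27 (2S,4S)-4,5-dimethoxy-2-[2-methoxy-4-(methoxymethoxy)phenyl]-7-(methoxymethoxy)-8-[(2R)-5-methyl-2-(prop-1-en-2-yl)-5-(triethylsilyloxy)hexyl]chromane (2,4-cis), via dimethyl acetal 25 (not isolated), via methoxy ortho-quinone methide 26 (not isolated)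
Conditions: 3,3'-bis(2,4,6-triisopropylphenyl)-1,1'-binaphthyl-2,2'-diyl hydrogen phosphate (10 mol %, the enantiomer that delivers 27), 24 (3 equiv), 23 (2 equiv), 5 Å MS, toluene, 0 °C → rt; Et3N quench
Reagents that add atoms: none
Why: Proposed new method: the acid and the orthoformate convert 20 into acetal 25, which loses methanol to give the C4-methoxy ortho-quinone methide 26, held as a hydrogen-bonded ion pair with the chiral phosphate; 23 then adds in an inverse-demand (4+2) cycloaddition. The closest known reaction types are the acid-promoted cycloaddition of salicylaldehyde acetals with styrenes to 2,4-cis-4-alkoxyflavans and the chiral phosphoric acid-catalysed cycloaddition of aryl-substituted ortho-quinone methides with styrenes; an alkoxy-substituted methide under chiral acid control is the untested part. Ring C closes by the (4+2) mode, with the oxadiene supplying O1–C8a–C4a–C4 and the styrene supplying C3–C2; if the process is stepwise, the C3–C4 bond forms first and the phenolic oxygen then captures the benzylic cation at C2 in a six-membered closure that restores the aromaticity of ring A. The C2 configuration is controlled by the chiral phosphate anion, which must shield one face of the bound methide, since the chain centre is too remote to matter. C4 is set relative to C2 by the endo approach of the aryl group to the (E)-methide, giving the 2,4-cis product, and is removed in step 16. Regiochemistry follows polarity, the nucleophilic CH2 terminus of the styrene bonding to the electrophilic methide carbon. The step needs the styrene to win over the isopropenyl group, which is secured by the two alkoxy donors on ring B and the excess of 23. The three oxygen donors on ring A let a weak acid ionise the acetal, so the acetals, the silyl ether and the alkene should survive.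

Step 15
Reactants: 27 (2S,4S)-4,5-dimethoxy-2-[2-methoxy-4-(methoxymethoxy)phenyl]-7-(methoxymethoxy)-8-[(2R)-5-methyl-2-(prop-1-en-2-yl)-5-(triethylsilyloxy)hexyl]chromane
Product: 28 (2S)-5-methoxy-2-[2-methoxy-4-(methoxymethoxy)phenyl]-7-(methoxymethoxy)-8-[(2R)-5-methyl-2-(prop-1-en-2-yl)-5-(triethylsilyloxy)hexyl]chroman-4-ol (both C4 epimers)
Conditions: PPTS (0.2 equiv), THF/H2O (4:1), rt
Reagents that add atoms: water, O
Why: Ionising hydrolysis of a benzylic methyl ether: the C4 cation is stabilised by three ortho and para oxygens of ring A, so a weak acid suffices while the acetals and the silyl ether persist. C4 becomes a mixture, which does not matter.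

Step 16
Reactants: 28 (2S)-5-methoxy-2-[2-methoxy-4-(methoxymethoxy)phenyl]-7-(methoxymethoxy)-8-[(2R)-5-methyl-2-(prop-1-en-2-yl)-5-(triethylsilyloxy)hexyl]chroman-4-ol
Product: 29 (2S)-5-methoxy-2-[2-methoxy-4-(methoxymethoxy)phenyl]-7-(methoxymethoxy)-8-[(2R)-5-methyl-2-(prop-1-en-2-yl)-5-(triethylsilyloxy)hexyl]chroman-4-one
Conditions: MnO2 (activated, 15 equiv), CH2Cl2, rt
Reagents that add atoms: none
Why: Manganese dioxide oxidation of an electron-rich benzylic alcohol under neutral heterogeneous conditions; both C4 epimers converge on the ketone, and C2 sees neither acid nor base.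

Step 17
Reactants: 29 (2S)-5-methoxy-2-[2-methoxy-4-(methoxymethoxy)phenyl]-7-(methoxymethoxy)-8-[(2R)-5-methyl-2-(prop-1-en-2-yl)-5-(triethylsilyloxy)hexyl]chroman-4-one
Product: 30 (2S)-7-hydroxy-2-(4-hydroxy-2-methoxyphenyl)-8-[(2R)-5-hydroxy-5-methyl-2-(prop-1-en-2-yl)hexyl]-5-methoxychroman-4-one
Conditions: aq. HCl (2 M)/MeOH/THF (1:4:2), rt → 40 °C
Reagents that add atoms: none
Why: Acid-catalysed solvolysis of two aryl methoxymethyl acetals and a tertiary silyl ether. Dilute acid at moderate temperature should stay below the threshold for protonating the isopropenyl group or ionising the carbinol, and avoids the base that would open the flavanone.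

## Compound list

1 | (S)-4-benzyloxazolidin-2-one | O=C1OC[C@H](Cc2ccccc2)N1 | starting material
2 | 3-methylbut-2-enoyl chloride | CC(C)=CC(=O)Cl | starting material
3 | N-lithio-(S)-4-benzyloxazolidin-2-one | [Li]N1C(=O)OC[C@@H]1Cc1ccccc1 | intermediate
4 | (S)-4-benzyl-3-(3-methylbut-2-enoyl)oxazolidin-2-one | CC(C)=CC(=O)N1[C@@H](Cc2ccccc2)COC1=O | intermediate
5 | 1-bromo-3-methylbut-2-ene | CC(C)=CCBr | starting material
6 | sodium (Z)-dienolate of 4 | C=C(C)/C=C(\[O-])N1[C@@H](Cc2ccccc2)COC1=O.[Na+] | intermediate
7 | (4S)-4-benzyl-3-[(2S)-5-methyl-2-(prop-1-en-2-yl)hex-4-enoyl]oxazolidin-2-one | CC(C)=CC[C@@H](C(C)=C)C(=O)N1[C@@H](Cc2ccccc2)COC1=O | intermediate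
8 | (4S)-4-benzyl-3-{(2S)-2-[(3,3-dimethyloxiran-2-yl)methyl]-3-methylbut-3-enoyl}oxazolidin-2-one, oxirane carbon as both epimers | CC1(C)OC1C[C@@H](C(C)=C)C(=O)N2[C@@H](Cc3ccccc3)COC2=O | intermediate
9 | (2S)-5-methyl-2-(prop-1-en-2-yl)hexane-1,5-diol | C=C(C)[C@H](CCC(C)(C)O)CO | intermediate
10 | (5S)-6-iodo-2-methyl-5-(prop-1-en-2-yl)hexan-2-ol | C=C(C)[C@H](CCC(C)(C)O)CI | intermediate
11 | triethyl{[(5S)-6-iodo-2-methyl-5-(prop-1-en-2-yl)hexan-2-yl]oxy}silane | C=C(C)[C@H](CCC(C)(C)O[Si](CC)(CC)CC)CI | intermediate
12 | 5-methoxyresorcinol | COc1cc(O)cc(O)c1 | starting material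
13 | 1-methoxy-3,5-bis(methoxymethoxy)benzene | COCOc1cc(OC)cc(OCOC)c1 | intermediate
14 | [4-methoxy-2,6-bis(methoxymethoxy)phenyl]lithium | [Li]c1c(OCOC)cc(OC)cc1OCOC | intermediate
15 | 2-iodo-5-methoxy-1,3-bis(methoxymethoxy)benzene | COCOc1cc(OC)cc(OCOC)c1I | intermediate
16 | [(2S)-5-methyl-2-(prop-1-en-2-yl)-5-(triethylsilyloxy)hexyl]zinc iodide | C=C(C)[C@H](CCC(C)(C)O[Si](CC)(CC)CC)C[Zn]I | intermediate
17 | triethyl{[(5R)-6-[4-methoxy-2,6-bis(methoxymethoxy)phenyl]-2-methyl-5-(prop-1-en-2-yl)hexan-2-yl]oxy}silane | C=C(C)[C@H](CCC(C)(C)O[Si](CC)(CC)CC)Cc1c(OCOC)cc(OC)cc1OCOC | intermediate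
18 | aryllithium from 17, lithiated at the ring position between the acetal and the methoxy group | C=C(C)[C@H](CCC(C)(C)O[Si](CC)(CC)CC)Cc1c(OCOC)cc(OC)c([Li])c1OCOC | intermediate
19 | 6-methoxy-2,4-bis(methoxymethoxy)-3-[(2R)-5-methyl-2-(prop-1-en-2-yl)-5-(triethylsilyloxy)hexyl]benzaldehyde | C=C(C)[C@H](CCC(C)(C)O[Si](CC)(CC)CC)Cc1c(OCOC)cc(OC)c(C=O)c1OCOC | intermediate
20 | 2-hydroxy-6-methoxy-4-(methoxymethoxy)-3-[(2R)-5-methyl-2-(prop-1-en-2-yl)-5-(triethylsilyloxy)hexyl]benzaldehyde | C=C(C)[C@H](CCC(C)(C)O[Si](CC)(CC)CC)Cc1c(OCOC)cc(OC)c(C=O)c1O | intermediate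
21 | 4-hydroxy-2-methoxybenzaldehyde | COc1cc(O)ccc1C=O | starting material
22 | 2-methoxy-4-(methoxymethoxy)benzaldehyde | COCOc1ccc(C=O)c(OC)c1 | intermediate
23 | 2-methoxy-4-(methoxymethoxy)-1-vinylbenzene | C=Cc1ccc(OCOC)cc1OC | intermediate
24 | trimethyl orthoformate | COC(OC)OC | starting material
25 | dimethyl acetal of 20 | C=C(C)[C@H](CCC(C)(C)O[Si](CC)(CC)CC)Cc1c(OCOC)cc(OC)c(C(OC)OC)c1O | intermediate
26 | (E)-6-(methoxymethylene)cyclohexa-2,4-dienone form of ring A (C4-methoxy ortho-quinone methide), chain (2R) | CO/C=C1\C(OC)=CC(OCOC)=C(C[C@@H](CCC(C)(C)O[Si](CC)(CC)CC)C(C)=C)C1=O | intermediate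
27 | (2S,4S)-4,5-dimethoxy-2-[2-methoxy-4-(methoxymethoxy)phenyl]-7-(methoxymethoxy)-8-[(2R)-5-methyl-2-(prop-1-en-2-yl)-5-(triethylsilyloxy)hexyl]chromane | C=C(C)[C@H](CCC(C)(C)O[Si](CC)(CC)CC)Cc1c(OCOC)cc(OC)c2c1O[C@H](c1ccc(OCOC)cc1OC)C[C@@H]2OC | intermediate
28 | (2S)-5-methoxy-2-[2-methoxy-4-(methoxymethoxy)phenyl]-7-(methoxymethoxy)-8-[(2R)-5-methyl-2-(prop-1-en-2-yl)-5-(triethylsilyloxy)hexyl]chroman-4-ol, C4 as both epimers | C=C(C)[C@H](CCC(C)(C)O[Si](CC)(CC)CC)Cc1c(OCOC)cc(OC)c2c1O[C@H](c1ccc(OCOC)cc1OC)CC2O | intermediate
29 | (2S)-5-methoxy-2-[2-methoxy-4-(methoxymethoxy)phenyl]-7-(methoxymethoxy)-8-[(2R)-5-methyl-2-(prop-1-en-2-yl)-5-(triethylsilyloxy)hexyl]chroman-4-one | C=C(C)[C@H](CCC(C)(C)O[Si](CC)(CC)CC)Cc1c(OCOC)cc(OC)c2c1O[C@H](c1ccc(OCOC)cc1OC)CC2=O | intermediate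
30 | (2S)-7-hydroxy-2-(4-hydroxy-2-methoxyphenyl)-8-[(2R)-5-hydroxy-5-methyl-2-(prop-1-en-2-yl)hexyl]-5-methoxychroman-4-one | C=C(C)[C@H](CCC(C)(C)O)Cc1c(O)cc(OC)c2c1O[C@H](c1ccc(O)cc1OC)CC2=O | target

## Step count and least certain steps

Total: 17 steps. Longest linear sequence: 13 steps (steps 1 to 6, 9, 10, 11, 14, 15, 16, 17).

**Step 14 (key step, the one step beyond established practice).**
- What may go wrong:
  - Poor facial discrimination at C2: the styrene offers the catalyst no hydrogen-bond handle, and the methide is flanked by two ortho substituents.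
  - Erosion of the C2 configuration by acid-mediated reopening of the C2–O1 bond of the product.
  - Cationic oligomerisation of the styrene, or Friedel–Crafts attack of the free ring A position on the oxocarbenium ion.
  - Slow acetal formation from the chelated, doubly ortho-substituted aldehyde.
- Fallback (known chemistry): it sets out from 17 and returns at 29. Arene 17 is lithiated as in step 10 and acylated with N-methoxy-N-methylacetamide to give the acetophenone F1. MgBr2·OEt2 removes the acetal next to the ketone to give the 2'-hydroxyacetophenone F2. Claisen–Schmidt condensation with aldehyde 22 (KOH, EtOH) gives the (E)-chalcone F3. Closure with NaOAc in refluxing EtOH gives 29 together with its (2R)-epimer F4. The two are separated by preparative chromatography on a chiral phase, and F4 is recycled by base equilibration through F3.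

**Step 9.**
- What may go wrong: slow transmetalation and reductive elimination at the doubly ortho-substituted arylpalladium centre. This would leave room for β-hydride elimination toward the conjugated diene, for protodezincation, and, through hydride elimination and reinsertion, for partial loss of configuration at C2''.
- Fallback: it sets out from 13 and returns at 17. Arene 13 is lithiated to 14 and treated with CuI (0.5 equiv) to give the lithium diarylcuprate F5. This much less basic nucleophile displaces iodide from 11 in THF/Et2O between −20 and 0 °C.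

**Step 11.**
- What may go wrong: incomplete discrimination between the two acetals, or loss of the silyl ether under Lewis acid.
- Fallback: it sets out from 19 and returns at 20. Methanolic HCl removes both acetals and the silyl group to give the dihydroxy aldehyde F6. CH3OCH2Cl with K2CO3 in acetone alkylates only the non-chelated para hydroxyl to give the mono-acetal F7. Excess Et3SiOTf with 2,6-lutidine gives the bis-silyl compound F8, and K2CO3 in MeOH cleaves its aryl silyl ether alone.

**Step 15.**
- What may go wrong: loss of a proton from the C4 cation to give the flav-3-ene, or ionisation at C2 with scrambling of that centre.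
- Fallback: it sets out from 27 and returns at 29, bypassing 28. DDQ in CH2Cl2 with aqueous pH 7 buffer abstracts hydride from C4, and the oxocarbenium ion is hydrolysed directly to the ketone. No new isolable compound is made (F0).

**Step 17.**
- What may go wrong: ionisation of the tertiary carbinol (methyl ether formation or dehydration), acid-catalysed addition of the C7 hydroxyl to the isopropenyl group, or partial racemisation through the chalcone.
- Fallback: it sets out from 29 and returns at 30. HF·pyridine in THF removes the silyl group to give the bis-acetal flavanone F9. Its aryl acetals are then exchanged under non-protic conditions with Me3SiOTf and 2,2'-bipyridyl in CH2Cl2 at 0 °C, and water hydrolyses the resulting silyl ethers.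

## Further compounds

F1 | step 14 | 1-{6-methoxy-2,4-bis(methoxymethoxy)-3-[(2R)-5-methyl-2-(prop-1-en-2-yl)-5-(triethylsilyloxy)hexyl]phenyl}ethan-1-one | C=C(C)[C@H](CCC(C)(C)O[Si](CC)(CC)CC)Cc1c(OCOC)cc(OC)c(C(C)=O)c1OCOC
F2 | step 14 | 1-{2-hydroxy-6-methoxy-4-(methoxymethoxy)-3-[(2R)-5-methyl-2-(prop-1-en-2-yl)-5-(triethylsilyloxy)hexyl]phenyl}ethan-1-one | C=C(C)[C@H](CCC(C)(C)O[Si](CC)(CC)CC)Cc1c(OCOC)cc(OC)c(C(C)=O)c1O
F3 | step 14 | (E)-1-{2-hydroxy-6-methoxy-4-(methoxymethoxy)-3-[(2R)-5-methyl-2-(prop-1-en-2-yl)-5-(triethylsilyloxy)hexyl]phenyl}-3-[2-methoxy-4-(methoxymethoxy)phenyl]prop-2-en-1-one | C=C(C)[C@H](CCC(C)(C)O[Si](CC)(CC)CC)Cc1c(OCOC)cc(OC)c(C(=O)/C=C/c2ccc(OCOC)cc2OC)c1O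
F4 | step 14 | (2R)-epimer of 29 | C=C(C)[C@H](CCC(C)(C)O[Si](CC)(CC)CC)Cc1c(OCOC)cc(OC)c2c1O[C@@H](c1ccc(OCOC)cc1OC)CC2=O
F5 | step 9 | lithium bis[4-methoxy-2,6-bis(methoxymethoxy)phenyl]cuprate | [Li+].COCOc1cc(OC)cc(OCOC)c1[Cu-]c1c(OCOC)cc(OC)cc1OCOC
F6 | step 11 | 2,4-dihydroxy-3-[(2R)-5-hydroxy-5-methyl-2-(prop-1-en-2-yl)hexyl]-6-methoxybenzaldehyde | C=C(C)[C@H](CCC(C)(C)O)Cc1c(O)cc(OC)c(C=O)c1O
F7 | step 11 | 2-hydroxy-3-[(2R)-5-hydroxy-5-methyl-2-(prop-1-en-2-yl)hexyl]-6-methoxy-4-(methoxymethoxy)benzaldehyde | C=C(C)[C@H](CCC(C)(C)O)Cc1c(OCOC)cc(OC)c(C=O)c1O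
F8 | step 11 | 6-methoxy-4-(methoxymethoxy)-3-[(2R)-5-methyl-2-(prop-1-en-2-yl)-5-(triethylsilyloxy)hexyl]-2-(triethylsilyloxy)benzaldehyde | C=C(C)[C@H](CCC(C)(C)O[Si](CC)(CC)CC)Cc1c(OCOC)cc(OC)c(C=O)c1O[Si](CC)(CC)CC
F0 | step 15 | none | none
F9 | step 17 | (2S)-8-[(2R)-5-hydroxy-5-methyl-2-(prop-1-en-2-yl)hexyl]-5-methoxy-2-[2-methoxy-4-(methoxymethoxy)phenyl]-7-(methoxymethoxy)chroman-4-one | C=C(C)[C@H](CCC(C)(C)O)Cc1c(OCOC)cc(OC)c2c1O[C@H](c1ccc(OCOC)cc1OC)CC2=O
A1 | alternative 1 | (E)-2'-hydroxychalcone with ring A fully substituted (same structure as F3) | C=C(C)[C@H](CCC(C)(C)O[Si](CC)(CC)CC)Cc1c(OCOC)cc(OC)c(C(=O)/C=C/c2ccc(OCOC)cc2OC)c1O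
A2 | alternative 1 | 3-methoxy-5-(methoxymethoxy)-6-[(2R)-5-methyl-2-(prop-1-en-2-yl)-5-(triethylsilyloxy)hexyl]-2-(trimethylsilyl)phenyl trifluoromethanesulfonate | C=C(C)[C@H](CCC(C)(C)O[Si](CC)(CC)CC)Cc1c(OCOC)cc(OC)c([Si](C)(C)C)c1OS(=O)(=O)C(F)(F)F
A3 | alternative 1 | (E)-3-[2-methoxy-4-(methoxymethoxy)phenyl]prop-2-enoic acid | COCOc1ccc(/C=C/C(=O)O)c(OC)c1
A4 | alternative 2 | 5-methoxy-2-[(2R)-5-methyl-2-(prop-1-en-2-yl)-5-(triethylsilyloxy)hexyl]-3-(triisopropylsilyloxy)phenol | C=C(C)[C@H](CCC(C)(C)O[Si](CC)(CC)CC)Cc1c(O)cc(OC)cc1O[Si](C(C)C)(C(C)C)C(C)C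
A5 | alternative 2 | 3-methoxycyclobut-2-en-1-one | COC1=CC(=O)C1
A6 | alternative 2 | triisopropyl{[(4R)-7-methyl-4-(prop-1-en-2-yl)-7-(triethylsilyloxy)oct-1-yn-1-yl]oxy}silane | C=C(C)[C@H](CCC(C)(C)O[Si](CC)(CC)CC)CC#CO[Si](C(C)C)(C(C)C)C(C)C
A7 | alternative 2 | 2-hydroxy-6-methoxy-3-[(2R)-5-methyl-2-(prop-1-en-2-yl)-5-(triethylsilyloxy)hexyl]-4-(triisopropylsilyloxy)benzaldehyde | C=C(C)[C@H](CCC(C)(C)O[Si](CC)(CC)CC)Cc1c(O[Si](C(C)C)(C(C)C)C(C)C)cc(OC)c(C=O)c1O
A8 | alternative 3 | (2S)-5,7-dihydroxy-2-[2-methoxy-4-(methoxymethoxy)phenyl]-8-[(2R)-5-methyl-2-(prop-1-en-2-yl)-5-(triethylsilyloxy)hexyl]chroman-4-one | C=C(C)[C@H](CCC(C)(C)O[Si](CC)(CC)CC)Cc1c(O)cc(O)c2c1O[C@H](c1ccc(OCOC)cc1OC)CC2=O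
A9 | alternative 3 | (2S)-2-[2-methoxy-4-(methoxymethoxy)phenyl]-6-[(3R)-1-(2,2-dimethyl-4-oxo-4H-1,3-dioxin-6-yl)-6-methyl-3-(prop-1-en-2-yl)-6-(triethylsilyloxy)heptyl]-2,3-dihydro-4H-pyran-4-one, C1 of the heptyl group as both epimers | C=C(C)[C@H](CCC(C)(C)O[Si](CC)(CC)CC)CC(C1=CC(=O)C[C@@H](c2ccc(OCOC)cc2OC)O1)C1=CC(=O)OC(C)(C)O1
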